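The runs were computed with made-up constants.

The pitfall is to take the two product readings for what has reacted: they count what has arrived as product, and the substrates may have gone elsewhere too.

| setting | Tuesday's | Wednesday's | Monday's | flask |
|---|---|---|---|---|
| left-handed substrate | 0.10 M | 0.10 M | 0.10 M | 0.10 M |
| right-handed substrate | 0.10 M | 0.10 M | 0.10 M | 0.10 M |
| reagent | 0.30 M | 0.30 M | 0.45 M | 0.300 M |
| free catalyst | 21 mM | 33 mM | 15 mM | 15 mM |
| remark | run made earlier | run made earlier | run made earlier |  |
| time |  |  |  | 4.0 h |

The flask holds 15 mM of free catalyst at 0.300 M of reagent. Tuesday's and Wednesday's runs share that reagent charge, so they can serve as a yardstick, but Monday's, at 0.45 M, cannot.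

| run | time / h | left-handed product / % | right-handed product / % |
|---|---|---|---|
| Tuesday's | 0.833 | 7 | 7 |
| Tuesday's | 1.50 | 5 | 6 |
| Tuesday's | 2.50 | 7 | 9 |
| Tuesday's | 3.00 | 9 | 6 |
| Tuesday's | 4.00 | 5 | 13 |
| Wednesday's | 0.833 | 5 | 5 |
| Wednesday's | 1.50 | 7 | 12 |
| Wednesday's | 2.50 | 9 | 11 |
| Wednesday's | 3.00 | 12 | 10 |
| Wednesday's | 4.00 | 12 | 14 |
| Monday's | 0.333 | 1 | 1 |
| Monday's | 1.00 | 4 | 3 |
| Monday's | 2.00 | 8 | 8 |
| Monday's | 3.00 | 10 | 9 |
| Monday's | 4.00 | 6 | 12 |

(standard deviation of a reading: 1.5 percentage points)

- free catalyst is single-handed; left-handed substrate and right-handed substrate are mirror images of each other, charged as a racemate, each of them at the stated concentration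
- an excess is the difference of the two amounts in percent of their sum
- an excess is below zero if the other one leads

- excess of left-handed product over right-handed product in the product at 5.0 min
- excess of left-handed product over right-handed product in the product at 4.0 h
- part of the left-handed substrate and right-handed substrate charged together that has reacted at 4.0 h

Single readings scatter by 1.5 percentage points, so I pool the 4.0 h rows of those two runs. Together they give 1.63 for N, the turnover number: moles of both products made by 4.0 h per mole of free catalyst charged, at this reagent charge. Taken singly, Tuesday's run reads 1.71 and Wednesday's 1.58, but with readings this scattered the two do not show whether N changes with the catalyst charge, so carrying N to the flask is my assumption. On that assumption I expect product of 12.2 % of the substrates charged in the flask, and the part reacted can stand above that.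

The forecast gives −6 % (range −25 % to 10 %) early, −15 % (range −35 % to −3 %) at 4.0 h, and 15 % reacted (range 11 % to 19 %). Of the shift in excess it says: “A drift with time is possible but unproven”. My figure counts product, and its 15 % is its answer for the part reacted.

    reagent ⇌ dormant form (K = 3.80, k = 0.00450 min⁻¹)
    free catalyst + right-handed substrate ⇌ catalyst intermediate B (K = 11.0 L mol⁻¹, k = 1.70 L mol⁻¹ min⁻¹)
    free catalyst + left-handed substrate ⇌ catalyst intermediate A (K = 3.40 L mol⁻¹, k = 1.50 L mol⁻¹ min⁻¹)
    left-handed substrate ⇌ right-handed substrate (k = 0.00180 min⁻¹)
    reagent + catalyst intermediate A → free catalyst + left-handed product (k = 0.180 L mol⁻¹ min⁻¹)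
    reagent + catalyst intermediate B → free catalyst + right-handed product (k = 0.0810 L mol⁻¹ min⁻¹)
    2 reagent → self-condensation product (k = 0.0100 L mol⁻¹ min⁻¹)

The flask gives 13.0 % at 5.0 min, then −13.8 % and 17.1 % reacted at 4.0 h, so the forecast's early excess lies 19 points low: left-handed product leads early, right-handed product at the end. Product in the flask stands at 5.63 % left-handed and 7.44 % right-handed, which makes N 1.74 against my 1.63. For the neighbouring flask with 0.0090 M of free catalyst, 1.63 gives 7.33 % product, and that flask holds 8.18 %.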